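**Plan**
- Retrosynthesis first cuts C2–Br and C3–Cl (late electrophilic halogenations of the pyrrole ring), then N–H back to N–Ts, the C2=C3 double bond back to an indoline, and C4–Br/C7–Br back to C4–Si/C7–Si.
- The bicycle is then opened at C3a–C7a, C4–C5 and C6–C7. The benzene ring carries substituents only at C4 and C7, the two carbons next to the ring-fusion atoms, and C5–C6 is bare. That is the pattern left by a diyne tethered through N1–C2–C3, whose two capped termini become C4 and C7, plus one molecule of acetylene.
- Last, the N–C(sp) ynamide bond and the N–CH2 bond are cut, giving a sulfonamide, a silylated homopropargyl alcohol and a silylated bromoalkyne.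
- Forward: the chain is assembled on nitrogen, both rings close in one cyclotrimerization, then Si→Br exchange, dehydrogenation, detosylation, C3 chlorination and C2 bromination.
- Stereochemistry: the target is planar and has no stereogenic element, so nothing has to be set or protected.

Key step: step 5

Remark: because the target is achiral, the request for a single enantiomer is met by the compound itself.

**Route**

Step 1
Reactants: 1 4-(trimethylsilyl)but-3-yn-1-ol; 2 tert-butyl N-(4-methylphenylsulfonyl)carbamate
Product: 3 tert-butyl N-(4-methylphenylsulfonyl)-N-[4-(trimethylsilyl)but-3-yn-1-yl]carbamate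
Conditions: PPh3, DIAD, THF, 0 °C → rt
Reagents that add atoms: none
Why: Mitsunobu N-alkylation of an acidic Boc-sulfonamide by a primary alkoxyphosphonium ion stops cleanly at mono-alkylation and avoids the E2 loss to an enyne that a homopropargyl halide would risk.

Step 2
Reactants: 3 tert-butyl N-(4-methylphenylsulfonyl)-N-[4-(trimethylsilyl)but-3-yn-1-yl]carbamate
Product: 4 4-methyl-N-[4-(trimethylsilyl)but-3-yn-1-yl]benzenesulfonamide
Conditions: TFA, CH2Cl2, 0 °C → rt
Reagents that add atoms: none
Why: Acidolytic Boc cleavage through the tert-butyl cation and decarboxylation is fast for an N-acyl sulfonamide, and the alkynylsilane should be inert to TFA at room temperature.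

Step 3
Reactants: 5 ethynyltrimethylsilane
Product: 6 (bromoethynyl)trimethylsilane
Conditions: NBS (1.05 equiv), AgNO3 (cat.), acetone, rt, dark
Reagents that add atoms: N-bromosuccinimide, BrN1C(=O)CCC1=O
Why: Silver-catalysed electrophilic bromination of a terminal alkyne via the silver acetylide is standard, and with near-stoichiometric NBS the C–H terminus should react before the C–Si terminus.

Step 4
Reactants: 4 4-methyl-N-[4-(trimethylsilyl)but-3-yn-1-yl]benzenesulfonamide; 6 (bromoethynyl)trimethylsilane
Product: 7 4-methyl-N-[4-(trimethylsilyl)but-3-yn-1-yl]-N-[(trimethylsilyl)ethynyl]benzenesulfonamide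
Conditions: CuSO4·5H2O (cat.), 1,10-phenanthroline (cat.), K2CO3, toluene, 65 °C
Reagents that add atoms: none
Why: Copper-catalysed Ullmann-type N-alkynylation of a secondary sulfonamide with a 1-bromoalkyne is the standard ynamide synthesis, and the mild carbonate base at moderate temperature is chosen to keep both C–Si bonds.

Step 5
Reactants: 7 4-methyl-N-[4-(trimethylsilyl)but-3-yn-1-yl]-N-[(trimethylsilyl)ethynyl]benzenesulfonamide; 8 acetylene
Product: 9 1-tosyl-4,7-bis(trimethylsilyl)indoline
Conditions: RhCl(PPh3)3 (10 mol%), HC≡CH (1 atm), toluene, 60 °C
Reagents that add atoms: none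
Why: Rh(I) binds both alkynes of 7 and undergoes oxidative cyclization to a bicyclic rhodacyclopentadiene, which forms C3a–C7a and closes the five-membered ring by intramolecular coupling of the two tethered alkynes, the three-atom N1–C2–C3 tether allowing no other ring size. Acetylene then coordinates and inserts into a Rh–C bond, and reductive elimination forms C4–C5 and C6–C7, closing the benzene ring by intermolecular annulation of the metallacycle with the third alkyne. The closest known reaction is the RhCl(PPh3)3-catalysed [2+2+2] cyclotrimerization of N-tosyl ynamide-tethered 1,6-diynes with alkynes to indolines; two silylated termini lie at the hindered edge of its scope, hence the raised loading and temperature. No stereocentre is formed. The step needs cross-trimerization to beat diyne self-coupling and acetylene oligomerization, which the two bulky Me3Si termini and a constant excess of the small partner should secure, while the tether and the symmetry of acetylene fix the regiochemistry so that silicon ends at C4 and C7.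

Step 6
Reactants: 9 1-tosyl-4,7-bis(trimethylsilyl)indoline
Product: 10 4,7-dibromo-1-tosylindoline
Conditions: Br2 (2.2 equiv), CH2Cl2, −20 °C → rt, dark; aq. Na2S2O3
Reagents that add atoms: bromine, BrBr
Why: Electrophilic ipso-bromodesilylation of aryltrimethylsilanes is favoured by β-silyl stabilisation of the arenium ion, so attack at C4 and C7 should outrun C–H bromination at C5 of the only weakly activated N-sulfonyl ring.

Step 7
Reactants: 10 4,7-dibromo-1-tosylindoline
Product: 11 4,7-dibromo-1-tosyl-1H-indole
Conditions: DDQ (2 equiv), chlorobenzene, reflux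
Reagents that add atoms: none
Why: DDQ dehydrogenation of an N-protected indoline (hydride abstraction followed by proton loss) is driven by aromatisation to the indole and leaves aryl bromides and the sulfonamide untouched.

Step 8
Reactants: 11 4,7-dibromo-1-tosyl-1H-indole
Product: 12 4,7-dibromo-1H-indole
Conditions: Cs2CO3, THF/MeOH (2:1), rt → 50 °C
Reagents that add atoms: none
Why: Methoxide cleaves the N–S bond of an N-sulfonylindole because the indolide, here further stabilised by two bromines, is a good leaving group, and these non-reductive conditions spare the aryl bromides.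

Step 9
Reactants: 12 4,7-dibromo-1H-indole
Product: 13 4,7-dibromo-3-chloro-1H-indole
Conditions: NCS (1.05 equiv), DMF, 0 °C → rt
Reagents that add atoms: N-chlorosuccinimide, ClN1C(=O)CCC1=O
Why: Electrophilic aromatic substitution of a free indole goes at C3, its most nucleophilic position, and one equivalent of NCS should stop at the monochloride.

Step 10
Reactants: 13 4,7-dibromo-3-chloro-1H-indole
Product: 14 2,4,7-tribromo-3-chloro-1H-indole
Conditions: NBS (1.0 equiv), CH2Cl2, 0 °C, dark
Reagents that add atoms: N-bromosuccinimide, BrN1C(=O)CCC1=O
Why: With C3 blocked by chlorine, electrophilic bromination of a 3-haloindole is directed to C2, the benzene ring being deactivated by its two bromines.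

**Compound list**
1 | 4-(trimethylsilyl)but-3-yn-1-ol | C[Si](C)(C)C#CCCO | starting material
2 | tert-butyl N-(4-methylphenylsulfonyl)carbamate | Cc1ccc(cc1)S(=O)(=O)NC(=O)OC(C)(C)C | starting material
3 | tert-butyl N-(4-methylphenylsulfonyl)-N-[4-(trimethylsilyl)but-3-yn-1-yl]carbamate | Cc1ccc(cc1)S(=O)(=O)N(CCC#C[Si](C)(C)C)C(=O)OC(C)(C)C | intermediate
4 | 4-methyl-N-[4-(trimethylsilyl)but-3-yn-1-yl]benzenesulfonamide | Cc1ccc(cc1)S(=O)(=O)NCCC#C[Si](C)(C)C | intermediate
5 | ethynyltrimethylsilane | C[Si](C)(C)C#C | starting material
6 | (bromoethynyl)trimethylsilane | C[Si](C)(C)C#CBr | intermediate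
7 | 4-methyl-N-[4-(trimethylsilyl)but-3-yn-1-yl]-N-[(trimethylsilyl)ethynyl]benzenesulfonamide | Cc1ccc(cc1)S(=O)(=O)N(CCC#C[Si](C)(C)C)C#C[Si](C)(C)C | intermediate
8 | acetylene | C#C | starting material
9 | 1-tosyl-4,7-bis(trimethylsilyl)indoline | Cc1ccc(cc1)S(=O)(=O)N1CCc2c([Si](C)(C)C)ccc([Si](C)(C)C)c21 | intermediate
10 | 4,7-dibromo-1-tosylindoline | Cc1ccc(cc1)S(=O)(=O)N1CCc2c(Br)ccc(Br)c21 | intermediate
11 | 4,7-dibromo-1-tosyl-1H-indole | Cc1ccc(cc1)S(=O)(=O)n1ccc2c(Br)ccc(Br)c21 | intermediate
12 | 4,7-dibromo-1H-indole | Brc1ccc(Br)c2[nH]ccc12 | intermediate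
13 | 4,7-dibromo-3-chloro-1H-indole | Clc1c[nH]c2c(Br)ccc(Br)c12 | intermediate
14 | 2,4,7-tribromo-3-chloro-1H-indole | Clc1c(Br)[nH]c2c(Br)ccc(Br)c12 | target

**Count**
Total steps: 10. Longest linear sequence: 9 (steps 1, 2, 4–10 from compound 1).

**Steps most likely to fail**

Step 5. Oxidative cyclization at rhodium may be too slow when both alkyne termini carry Me3Si groups, so that acetylene oligomerization and catalyst decay use up the gas while the diyne is returned. The fallback sets out from 7 and replaces catalysis by a stepwise titanium-mediated assembly, for which silylated alkynes are favourable substrates. Ti(OiPr)4 with two equivalents of i-PrMgCl in ether at −50 °C should convert 7 into the bicyclic 2,5-bis(trimethylsilyl)titanacyclopentadiene F1. Ethynyl p-tolyl sulfone should then insert, and transfer of the sulfinate from carbon to titanium aromatises the new ring to the aryltitanium sulfinate F2 (titanium at C6 as drawn; the C5 isomer serves equally). Protonolysis with dilute aqueous acid should return the route at 9.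

Step 6. Electrophilic attack may go in part to the C–H position para to nitrogen (C5), or traces of HBr may protodesilylate, instead of clean ipso substitution at both silicon-bearing carbons. The fallback sets out from 9 and moves the halogenation onto boron. BBr3 in CH2Cl2 should exchange only the C–Si bonds, since it does not borylate C–H positions of such an arene, giving 4,7-bis(dibromoboryl)-1-tosylindoline F3. Treatment with pinacol and Et3N should give 1-tosyl-4,7-bis(4,4,5,5-tetramethyl-1,3,2-dioxaborolan-2-yl)indoline F4. Copper(II) bromide in aqueous methanol at 80 °C should then effect bromodeboronation and return the route at 10.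

Step 7. Hydride abstraction from the electron-poor, N-sulfonylated indoline may be sluggish, leading to incomplete dehydrogenation or decomposition on long heating. The fallback sets out from 10 and uses elimination in place of oxidation. t-BuOK in DMSO at room temperature should remove H-2 with loss of p-toluenesulfinate from nitrogen to give 4,7-dibromo-3H-indole F5, which tautomerises in the flask to the 1H-indole. The route is rejoined at 12, with step 8 no longer needed. The temperature is kept low to avoid base-induced loss of the aryl bromides.

**Further compounds**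
F1 | step 5 | bicyclic diisopropoxy-2,5-bis(trimethylsilyl)titanacyclopentadiene fused to the N-tosylpyrrolidine ring | CC(C)O[Ti]1(OC(C)C)C([Si](C)(C)C)=C2CCN(S(=O)(=O)c3ccc(C)cc3)C2=C1[Si](C)(C)C
F2 | step 5 | [1-tosyl-4,7-bis(trimethylsilyl)indolin-6-yl]titanium diisopropoxide p-toluenesulfinate | CC(C)O[Ti](OC(C)C)(OS(=O)c1ccc(C)cc1)c1cc([Si](C)(C)C)c2CCN(S(=O)(=O)c3ccc(C)cc3)c2c1[Si](C)(C)C
F3 | step 6 | 4,7-bis(dibromoboryl)-1-tosylindoline | Cc1ccc(cc1)S(=O)(=O)N1CCc2c(B(Br)Br)ccc(B(Br)Br)c21
F4 | step 6 | 1-tosyl-4,7-bis(4,4,5,5-tetramethyl-1,3,2-dioxaborolan-2-yl)indoline | Cc1ccc(cc1)S(=O)(=O)N1CCc2c(B3OC(C)(C)C(C)(C)O3)ccc(B3OC(C)(C)C(C)(C)O3)c21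
F5 | step 7 | 4,7-dibromo-3H-indole | Brc1ccc(Br)c2N=CCc12
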